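**Plan**

Ring numbering of the target: C1 = CH bearing the pent-1-en-2-yl unit, C2 = CH bearing the 3-oxobutyl chain, C3 = CMe2, C4 = CH2.

1. The retrosynthesis cuts, in this order: the linoleate C–O bond; the C1–C(=CH2) bond (alkenyl exchanged for boron); the C1–B and C2–H bonds, which leads back to an achiral cyclobutene with a C1=C2 double bond; and the C2–CH2 bond of the side chain, which leads back to 2,2-dimethylcyclobutanone.
2. In the forward direction the four-membered ring is bought, not closed. The masked oxobutyl chain is joined to C2, H and B are added across C1=C2, boron at C1 is exchanged for the silyloxypentenyl unit, and the linoleate is attached last.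
3. Both stereocentres come from one catalyst-controlled syn-hydroboration of the planar cyclobutene. H goes to C2 and B to C1 on the same face, so the two carbon substituents end up trans by necessity. The boron-to-carbon exchange is stereoretentive.
4. The enabling feature is the quaternary C3 (CMe2) next to C2 in the cyclobutane. It leaves the ketone only one enolisable side, so the double bond is placed exactly at C1=C2, and it steers Cu and B to C1. The strain of the cyclobutene C1=C2 bond makes a trialkyl-substituted alkene reactive toward Cu–H.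

Key step: step 3

Remark: 2,2-dimethylcyclobutanone is taken as a purchasable building block; the ligand antipode in step 3 is whichever one delivers the drawn enantiomer in a pilot run, since the sense of induction cannot be assigned beforehand.

**Step 1**
Reactants: 1 2,2-dimethylcyclobutan-1-one
Product: 3 4,4-dimethylcyclobut-1-en-1-yl trifluoromethanesulfonate, via lithium enolate 2 (not isolated)
Conditions: LDA, THF, −78 °C; PhNTf2, −78 → 0 °C
Reagents that add atoms: N-phenylbis(trifluoromethanesulfonimide), O=S(=O)(N(c1ccccc1)S(=O)(=O)C(F)(F)F)C(F)(F)F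
Why: Enolate O-triflation; because the other α-carbon is quaternary, deprotonation can occur only at the ring CH2, so a single enol triflate with the double bond at the future C1=C2 should form.

**Step 2**
Reactants: 3 4,4-dimethylcyclobut-1-en-1-yl trifluoromethanesulfonate; 4 2-(2-bromoethyl)-2-methyl-1,3-dioxolane
Product: 6 2-[2-(4,4-dimethylcyclobut-1-en-1-yl)ethyl]-2-methyl-1,3-dioxolane, via alkylmagnesium bromide 5 (not isolated)
Conditions: 4, Mg, THF, 25 °C; then 3, Fe(acac)3 (5 mol %), THF/NMP, −30 → 0 °C
Reagents that add atoms: none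
Why: Iron-catalysed Kumada-type coupling of an alkenyl triflate with a functionalised primary alkyl Grignard reagent is fast at low temperature and tolerates the ketal, so the masked oxobutyl chain should be joined to the sp2 carbon next to CMe2 without moving the double bond.

**Step 3**
Reactants: 6 2-[2-(4,4-dimethylcyclobut-1-en-1-yl)ethyl]-2-methyl-1,3-dioxolane
Product: 7 2-{(1S,2R)-3,3-dimethyl-2-[2-(2-methyl-1,3-dioxolan-2-yl)ethyl]cyclobutyl}-4,4,5,5-tetramethyl-1,3,2-dioxaborolane
Conditions: CuCl (5 mol %), DTBM-SEGPHOS (5.5 mol %, the enantiomer that gives 7), KOtBu (10 mol %), HBpin, cyclohexane, 23 °C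
Reagents that add atoms: pinacolborane, [H]B1OC(C)(C)C(C)(C)O1
Why: The ligated copper hydride formed from CuCl, KOtBu and HBpin adds syn across the strained ring C=C bond of 6, with hydride going to the chain-bearing carbon next to CMe2 and copper to the ring CH, and the secondary cyclobutyl–copper bond is then exchanged for C–B by sigma-bond metathesis with HBpin with retention, which regenerates Cu–H. The closest known reaction types are the CuH-catalysed asymmetric hydroboration of alkenes and the CuH-catalysed hydrofunctionalisation of 1-substituted cyclobutenes, where ring strain makes a trisubstituted alkene reactive. No ring is closed in this step, the four-membered ring being carried from 1. Both stereocentres arise together: their trans relation is fixed by the syn addition itself (H and B enter on one face, so the chain on the neighbouring carbon is turned to the other face), and the absolute configuration (S at the boron-bearing carbon, R at the chain-bearing carbon) is set by the face selection of the chiral bisphosphine–copper hydride. The step needs regioselectivity, which the quaternary CMe2 carbon beside the substituted alkene carbon and the preference of copper for the less substituted carbon should secure, and enantioface selectivity, which rests on the ligand; the dioxolane is inert to Cu–H and HBpin.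

**Step 4**
Reactants: 8 pent-4-yn-1-ol
Product: 9 4-bromopent-4-en-1-ol
Conditions: HBr, Et4NBr, CH2Cl2, 40 °C
Reagents that add atoms: hydrogen bromide, Br
Why: Markovnikov hydrobromination of a terminal alkyne with ammonium hydrogen dibromide should place bromine on the internal carbon and give the 2-bromo-1-alkene.

**Step 5**
Reactants: 9 4-bromopent-4-en-1-ol
Product: 10 [(4-bromopent-4-en-1-yl)oxy](tert-butyl)dimethylsilane
Conditions: TBSCl, imidazole, CH2Cl2, 23 °C
Reagents that add atoms: tert-butyldimethylsilyl chloride, CC(C)(C)[Si](C)(C)Cl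
Why: Standard silylation of a primary alcohol masks the hydroxyl group for the organolithium chemistry of step 6.

**Step 6**
Reactants: 7 2-{(1S,2R)-3,3-dimethyl-2-[2-(2-methyl-1,3-dioxolan-2-yl)ethyl]cyclobutyl}-4,4,5,5-tetramethyl-1,3,2-dioxaborolane; 10 [(4-bromopent-4-en-1-yl)oxy](tert-butyl)dimethylsilane
Product: 14 tert-butyl[(4-{(1S,2R)-3,3-dimethyl-2-[2-(2-methyl-1,3-dioxolan-2-yl)ethyl]cyclobutyl}pent-4-en-1-yl)oxy]dimethylsilane, via alkenyllithium 11 (not isolated), via lithium boronate complex 12 (not isolated), via beta-iodoalkyl boronic ester 13 (not isolated)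
Conditions: 10, t-BuLi (2 equiv), Et2O, −78 °C; 7, THF, −78 → 0 °C; I2, THF/MeOH, −78 °C; NaOMe, MeOH, −78 → 23 °C
Reagents that add atoms: none
Why: Zweifel olefination, in which the alkenyllithium from Br/Li exchange adds to boron, iodination of the alkenyl group triggers 1,2-migration of the cyclobutyl carbon from boron to carbon with retention, and methoxide-induced anti elimination of boron and iodide gives the 1,1-disubstituted alkene with both ring stereocentres unchanged.

**Step 7**
Reactants: 14 tert-butyl[(4-{(1S,2R)-3,3-dimethyl-2-[2-(2-methyl-1,3-dioxolan-2-yl)ethyl]cyclobutyl}pent-4-en-1-yl)oxy]dimethylsilane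
Product: 15 4-[(1R,2S)-2-(5-hydroxypent-1-en-2-yl)-4,4-dimethylcyclobutyl]butan-2-one
Conditions: AcOH/THF/H2O (3:1:1), 45 °C
Reagents that add atoms: water, O
Why: Aqueous acetic acid should hydrolyse the dioxolane and the primary silyl ether while being too weak an acid to protonate the 1,1-disubstituted alkene beside the cyclobutane, and neither stereocentre is alpha to the liberated ketone.

**Step 8**
Reactants: 15 4-[(1R,2S)-2-(5-hydroxypent-1-en-2-yl)-4,4-dimethylcyclobutyl]butan-2-one; 16 (9Z,12Z)-octadeca-9,12-dienoic acid (linoleic acid)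
Product: 18 4-[(1S,2R)-3,3-dimethyl-2-(3-oxobutyl)cyclobutyl]pent-4-en-1-yl (9Z,12Z)-octadeca-9,12-dienoate (IN0146), via O-acylisourea 17 (not isolated)
Conditions: EDC·HCl, DMAP (cat.), CH2Cl2, 0 → 23 °C
Reagents that add atoms: none
Why: Steglich esterification of the primary alcohol under neutral conditions should leave the skipped (Z,Z)-diene, the ketone and the 1,1-disubstituted alkene untouched.

**Compound list**

1 | 2,2-dimethylcyclobutan-1-one | CC1(C)CCC1=O | starting material
2 | lithium 4,4-dimethylcyclobut-1-en-1-olate | [Li]OC1=CCC1(C)C | intermediate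
3 | 4,4-dimethylcyclobut-1-en-1-yl trifluoromethanesulfonate | CC1(C)CC=C1OS(=O)(=O)C(F)(F)F | intermediate
4 | 2-(2-bromoethyl)-2-methyl-1,3-dioxolane | CC1(CCBr)OCCO1 | starting material
5 | [2-(2-methyl-1,3-dioxolan-2-yl)ethyl]magnesium bromide | CC1(CC[Mg]Br)OCCO1 | intermediate
6 | 2-[2-(4,4-dimethylcyclobut-1-en-1-yl)ethyl]-2-methyl-1,3-dioxolane | CC1(CCC2=CCC2(C)C)OCCO1 | intermediate
7 | 2-{(1S,2R)-3,3-dimethyl-2-[2-(2-methyl-1,3-dioxolan-2-yl)ethyl]cyclobutyl}-4,4,5,5-tetramethyl-1,3,2-dioxaborolane | CC1(C)OB(OC1(C)C)[C@H]2CC(C)(C)[C@@H]2CCC3(C)OCCO3 | intermediate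
8 | pent-4-yn-1-ol | C#CCCCO | starting material
9 | 4-bromopent-4-en-1-ol | C=C(Br)CCCO | intermediate
10 | [(4-bromopent-4-en-1-yl)oxy](tert-butyl)dimethylsilane | C=C(Br)CCCO[Si](C)(C)C(C)(C)C | intermediate
11 | {5-[(tert-butyldimethylsilyl)oxy]pent-1-en-2-yl}lithium | [Li]C(=C)CCCO[Si](C)(C)C(C)(C)C | intermediate
12 | lithium boronate complex of 7 and 11 | [Li+].CC1(C)O[B-](OC1(C)C)(C(=C)CCCO[Si](C)(C)C(C)(C)C)[C@H]2CC(C)(C)[C@@H]2CCC3(C)OCCO3 | intermediate
13 | 2-[5-(tert-butyldimethylsilyloxy)-1-iodo-2-{(1S,2R)-3,3-dimethyl-2-[2-(2-methyl-1,3-dioxolan-2-yl)ethyl]cyclobutyl}pentan-2-yl]-4,4,5,5-tetramethyl-1,3,2-dioxaborolane (both epimers at the boron-bearing carbon) | ICC(CCCO[Si](C)(C)C(C)(C)C)(B1OC(C)(C)C(C)(C)O1)[C@H]2CC(C)(C)[C@@H]2CCC3(C)OCCO3 | intermediate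
14 | tert-butyl[(4-{(1S,2R)-3,3-dimethyl-2-[2-(2-methyl-1,3-dioxolan-2-yl)ethyl]cyclobutyl}pent-4-en-1-yl)oxy]dimethylsilane | C=C(CCCO[Si](C)(C)C(C)(C)C)[C@H]1CC(C)(C)[C@@H]1CCC2(C)OCCO2 | intermediate
15 | 4-[(1R,2S)-2-(5-hydroxypent-1-en-2-yl)-4,4-dimethylcyclobutyl]butan-2-one | C=C(CCCO)[C@H]1CC(C)(C)[C@@H]1CCC(C)=O | intermediate
16 | (9Z,12Z)-octadeca-9,12-dienoic acid | CCCCC/C=C\C/C=C\CCCCCCCC(=O)O | starting material
17 | O-linoleoyl isourea of EDC | CCN=C(NCCCN(C)C)OC(=O)CCCCCCC/C=C\C/C=C\CCCCC | intermediate
18 | 4-[(1S,2R)-3,3-dimethyl-2-(3-oxobutyl)cyclobutyl]pent-4-en-1-yl (9Z,12Z)-octadeca-9,12-dienoate (IN0146) | C=C(CCCOC(=O)CCCCCCC/C=C\C/C=C\CCCCC)[C@H]1CC(C)(C)[C@@H]1CCC(C)=O | target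

**Step count and risks**

Total step count: 8. Longest linear sequence: 6 (steps 1, 2, 3, 6, 7, 8).

Steps most likely to fail:

1. Step 3. Hydrocupration of the trialkyl-substituted alkene flanked by the quaternary carbon may be sluggish, and face discrimination by the catalyst may be insufficient; a racemic background hydroboration by borane formed from HBpin would erode it further. The fallback sets out from 6 and comes back at 7, and replaces catalyst control by a stoichiometric chiral borane whose adduct can be enriched by crystallisation. Compound 6 would be hydroborated with monoisopinocampheylborane (prepared from (+)-alpha-pinene, antipode chosen by analogy with 1-alkylcycloalkenes and to be confirmed) in THF at −25 °C to give the isopinocampheyl(cyclobutyl)borane F1. Treatment with excess acetaldehyde would expel alpha-pinene and give the diethyl boronate F2, and transesterification with pinacol would give 7.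

2. Step 6. Ate-complex formation at the hindered secondary boronic ester may be incomplete, or iodine may be consumed unproductively, so that the boron-to-carbon migration does not go to completion. The fallback sets out from 7 and comes back at 14, and replaces the 1,2-metallate shift by a radical cross-coupling. Compound 7 would be converted with KHF2 in MeOH/H2O into the potassium trifluoroborate F3. F3 would then be coupled with bromide 10 under nickel/photoredox dual catalysis (iridium photocatalyst, NiCl2·dme, dtbbpy, 2,6-lutidine, dioxane, blue light). The C1 cyclobutyl radical should be captured by nickel on the face away from the C2 substituent, so the trans isomer 14 is expected whatever the configuration at C1 before oxidation.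

3. Step 2. Reduction or homocoupling of the Grignard reagent may outrun cross-coupling at the hindered, strained cyclobutenyl C–O bond. The fallback sets out from 3 and comes back at 6, and uses a borane nucleophile with palladium instead. 2-Ethenyl-2-methyl-1,3-dioxolane F4 would be hydroborated with 9-BBN in THF to the B-alkyl-9-BBN F5. F5 would be joined to triflate 3 by a B-alkyl Suzuki–Miyaura coupling (PdCl2(dppf), K3PO4, THF/DMF/H2O, 50 °C) to give 6.

**Further compounds**

F1 | step 3 | {(1S,2R)-3,3-dimethyl-2-[2-(2-methyl-1,3-dioxolan-2-yl)ethyl]cyclobutyl}(isopinocampheyl)borane | C[C@H]1[C@H](B[C@H]2CC(C)(C)[C@@H]2CCC3(C)OCCO3)C[C@@H]4C[C@H]1C4(C)C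
F2 | step 3 | diethyl {(1S,2R)-3,3-dimethyl-2-[2-(2-methyl-1,3-dioxolan-2-yl)ethyl]cyclobutyl}boronate | CCOB(OCC)[C@H]1CC(C)(C)[C@@H]1CCC2(C)OCCO2
F3 | step 6 | potassium {(1S,2R)-3,3-dimethyl-2-[2-(2-methyl-1,3-dioxolan-2-yl)ethyl]cyclobutyl}trifluoroborate | [K+].F[B-](F)(F)[C@H]1CC(C)(C)[C@@H]1CCC2(C)OCCO2
F4 | step 2 | 2-ethenyl-2-methyl-1,3-dioxolane | C=CC1(C)OCCO1
F5 | step 2 | 9-[2-(2-methyl-1,3-dioxolan-2-yl)ethyl]-9-borabicyclo[3.3.1]nonane | CC1(CCB2C3CCCC2CCC3)OCCO1
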